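**Retrosynthetic overview**
1. The γ-hydroxy-α,β-unsaturated lactone (C=C in ring B, tertiary OH at the ring B/C junction) comes from a β,γ-epoxy lactone by E1cB opening; the epoxide comes from the ring B alkene of a Diels–Alder adduct.
2. Ring B and the lactone (ring D) are closed together by an ester-tethered intramolecular Diels–Alder reaction between a 3-(cyclohexenyl)acrylate, which brings ring C, and the cyclopentene of ring A.
3. Enabling feature: the CH3-bearing carbon of the piperidine (ring E, C2) and the CH3/O-bearing carbon of ring A are 1,4-related across the bond from ring E C6 to ring A; without N and the two methyl groups they are the two carbonyl carbons of a 2,2'-bi(cyclopentanone), and its meso form has the required C6/ring A relative configuration.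
4. Ring E is therefore made from a cyclopentanone: Me3Al-promoted Beckmann ring expansion of its E-oxime mesylate inserts N into the C(=O)–Cα bond and methylates the former carbonyl carbon, the same reagent methylates the other (enone) carbonyl, and i-Bu2AlH sets the cis-2,6 relationship.
5. Order of ring formation: ring A and the second cyclopentane (oxidative enolate dimerization of cyclopentanone, ketoreductase desymmetrization), then ring E by ring expansion, then rings B and D by cycloaddition with ring C preformed.

Key step: step 7

Remark: the meso and dl forms of the bi(cyclopentanone) are taken to be separable and to interconvert with base, and a ketoreductase of the stated selectivity is taken to be found in a commercial screening panel.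

Step 1
Reactants: 1 cyclopentanone (two molecules)
Product: 2 meso-(1R,1'S)-[1,1'-bi(cyclopentane)]-2,2'-dione
Conditions: LiN(i-Pr)2, THF, −78 °C; CuCl2, DMF, −78 → 23 °C; chromatography, dl isomer re-equilibrated with DBU and recycled
Reagents that add atoms: none
Why: Oxidative coupling of the lithium enolate with CuCl2 joins two nucleophilic α-carbons to the 1,4-diketone; both new stereocentres are epimerizable, so the meso isomer is taken by separation and the dl isomer is recycled by base equilibration.

Step 2
Reactants: 2 meso-(1R,1'S)-[1,1'-bi(cyclopentane)]-2,2'-dione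
Product: 3 (2R)-2-[(1S,2R)-2-hydroxycyclopentyl]cyclopentan-1-one
Conditions: ketoreductase (NADPH-dependent, from a screening panel), NADP+ (cat.), i-PrOH, KH2PO4/K2HPO4 buffer pH 7, 30 °C
Reagents that add atoms: none
Why: Enzymatic desymmetrizing ketone reduction: the enzyme should accept only the carbonyl flanked by the S-configured α-carbon and deliver hydride to the face that gives the R carbinol trans to the ring substituent, which fixes the absolute configuration of both α-stereocentres and avoids lactol formation with the remaining ketone.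

Step 3
Reactants: 3 (2R)-2-[(1S,2R)-2-hydroxycyclopentyl]cyclopentan-1-one
Product: 6 (5R)-5-[(1S,2R)-2-hydroxycyclopentyl]cyclopent-2-en-1-one, via bis-silyl enol ether 4 (not isolated), via silyl ether enone 5 (not isolated)
Conditions: LiN(i-Pr)2 (2.2 equiv), Me3SiCl, THF, −78 °C; Pd(OAc)2 (1.05 equiv), MeCN, 23 °C; citric acid, MeOH–H2O
Reagents that add atoms: none
Why: Saegusa–Ito oxidation: kinetic deprotonation at the unsubstituted α'-CH2 gives the enol silane regioselectively and palladation/β-hydride elimination installs the enone C=C without touching the existing stereocentres (no new stereocentre).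

Step 4
Reactants: 6 (5R)-5-[(1S,2R)-2-hydroxycyclopentyl]cyclopent-2-en-1-one
Product: 7 (5R)-5-[(1S)-2-oxocyclopentyl]cyclopent-2-en-1-one
Conditions: Dess–Martin periodinane, CH2Cl2, 0 → 23 °C
Reagents that add atoms: none
Why: Dess–Martin oxidation of the secondary alcohol under near-neutral conditions should regenerate the cyclopentanone without epimerizing the two α-stereocentres (no new stereocentre).

Step 5
Reactants: 7 (5R)-5-[(1S)-2-oxocyclopentyl]cyclopent-2-en-1-one
Product: 8 (5R)-5-[(1S,2E)-2-(hydroxyimino)cyclopentyl]cyclopent-2-en-1-one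
Conditions: NH2OH·HCl (1.05 equiv), NaOAc, MeOH, 0 °C
Reagents that add atoms: hydroxylamine hydrochloride, Cl.NO
Why: Oxime formation should occur at the saturated cyclopentanone, which is more electrophilic than the conjugated enone carbonyl, and the E geometry (OH anti to the substituted α-carbon) is favoured on steric grounds (no new sp3 stereocentre).

Step 6
Reactants: 8 (5R)-5-[(1S,2E)-2-(hydroxyimino)cyclopentyl]cyclopent-2-en-1-one
Product: 9 (5R)-5-[(1S,2E)-2-(methanesulfonyloxyimino)cyclopentyl]cyclopent-2-en-1-one
Conditions: MeSO2Cl, Et3N, CH2Cl2, −20 °C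
Reagents that add atoms: methanesulfonyl chloride, CS(=O)(=O)Cl
Why: O-sulfonylation of the oxime at low temperature activates the N–O bond for the rearrangement and retains the E geometry (no new stereocentre).

Step 7
Reactants: 9 (5R)-5-[(1S,2E)-2-(methanesulfonyloxyimino)cyclopentyl]cyclopent-2-en-1-one
Product: 12 (1R,5R)-1-methyl-5-[(2S,6S)-6-methylpiperidin-2-yl]cyclopent-2-en-1-ol, via imino enone 10 (not isolated), via imino carbinol 11 (not isolated)
Conditions: Me3Al (6 equiv), CH2Cl2, −78 → 0 °C then 23 °C; i-Bu2AlH (4 equiv), −78 → 0 °C; aqueous KNaC4H4O6 work-up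
Reagents that add atoms: trimethylaluminium, C[Al](C)C
Why: Me3Al ionizes the mesylate of the E-oxime while the anti-periplanar C–C bond (from the oxime carbon to the ring carbon that carries ring A) shifts from carbon to nitrogen with retention, so the cyclopentane is expanded to the six-membered cyclic nitrilium (imidoyl) species, which takes a methyl group from aluminium at carbon to give imine 10; this is the organoaluminium-promoted Beckmann rearrangement–alkylation known for 2-substituted cyclopentanone oxime sulfonates. The excess Me3Al then adds 1,2 to the cyclopentenone carbonyl (the usual course of Me3Al with enones in CH2Cl2) to give 11, and i-Bu2AlH reduces the 2-methyl-Δ1-piperideine to the amine. Ring E is the only ring closed, and it is closed by the 1,2-shift ring expansion (five-membered carbocycle to six-membered azacycle), not by a cyclization. The migrating carbon keeps its configuration (piperidine C2 of 12); the CH3-bearing piperidine carbon is set by axial hydride attack on the half-chair imine whose other α-substituent is equatorial, which gives the cis-2,6 product; the carbinol carbon is set by methyl delivery to the carbonyl face anti to the neighbouring ring substituent, which places OH cis to the piperidine. The step needs the right α-carbon to migrate, secured by the E-oxime geometry (leaving group anti to the substituted α-carbon), and 1,2- instead of 1,4-methylation, secured by the oxophilic, copper-free alane. Interception of the nitrilium ion by the carbonyl or alkoxide oxygen is not expected, because the bridged imidate so formed would carry a bridgehead C=N bond.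

Step 8
Reactants: 12 (1R,5R)-1-methyl-5-[(2S,6S)-6-methylpiperidin-2-yl]cyclopent-2-en-1-ol
Product: 13 1-[(2S,6S)-2-[(1R,2R)-2-hydroxy-2-methylcyclopent-3-en-1-yl]-6-methylpiperidin-1-yl]ethan-1-one
Conditions: Ac2O, pyridine, 23 → 40 °C
Reagents that add atoms: acetic anhydride, CC(=O)OC(C)=O
Why: N-Acylation of the secondary amine should be selective because the tertiary allylic alcohol is far less nucleophilic (no new stereocentre).

Step 9
Reactants: 14 cyclohex-1-ene-1-carbaldehyde; 15 malonic acid
Product: 16 (2E)-3-(cyclohex-1-en-1-yl)prop-2-enoic acid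
Conditions: pyridine, piperidine (cat.), 90 °C
Reagents that add atoms: none
Why: Knoevenagel–Doebner condensation with decarboxylation gives the E-dienoic acid under thermodynamic control of the alkene geometry.

Step 10
Reactants: 13 1-[(2S,6S)-2-[(1R,2R)-2-hydroxy-2-methylcyclopent-3-en-1-yl]-6-methylpiperidin-1-yl]ethan-1-one; 16 (2E)-3-(cyclohex-1-en-1-yl)prop-2-enoic acid
Product: 18 (1R,5R)-5-[(2S,6S)-1-acetyl-6-methylpiperidin-2-yl]-1-methylcyclopent-2-en-1-yl (2E)-3-(cyclohex-1-en-1-yl)prop-2-enoate, via acid chloride 17 (not isolated)
Conditions: 16, (COCl)2, DMF (cat.), CH2Cl2, 0 → 23 °C, evaporate; 13, LiN(SiMe3)2, THF, −78 °C, then the acid chloride, −78 → 0 °C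
Reagents that add atoms: none
Why: Acylation of the lithium alkoxide of the hindered tertiary alcohol with the acid chloride is the reliable way to a tertiary ester and changes no stereocentre.

Step 11
Reactants: 18 (1R,5R)-5-[(2S,6S)-1-acetyl-6-methylpiperidin-2-yl]-1-methylcyclopent-2-en-1-yl (2E)-3-(cyclohex-1-en-1-yl)prop-2-enoate
Product: 19 Diels–Alder adduct: pentacyclic β,γ-unsaturated γ-lactone with the ring B C=C between the ring B/C junction carbon and the CH next to the lactone α-carbon, lactone trans-fused to ring B, ring A cis-fused to rings B and D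
Conditions: toluene (0.01 M), BHT, sealed tube, 185 °C
Reagents that add atoms: none
Why: Thermal intramolecular Diels–Alder reaction of the dienoate with the cyclopentene C=C: the three-atom ester tether allows bonding only to the alkene face syn to the ester oxygen, which makes the two ring A/B junction hydrogens cis, and the transition state that keeps ring A away from the diene (exo) should place the ring B/C junction hydrogen trans to the neighbouring ring A/B junction hydrogen and give the trans-fused lactone.

Step 12
Reactants: 19 Diels–Alder adduct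
Product: 20 β,γ-epoxy lactone: epoxide of the ring B alkene of 19 with the oxygen on the ring B face opposite to ring A
Conditions: mCPBA, CH2Cl2, 0 °C
Reagents that add atoms: 3-chloroperoxybenzoic acid, OOC(=O)c1cccc(Cl)c1
Why: Prilezhaev epoxidation of the only C=C should occur from the face anti to the cis-fused ring A, whose axial CH2 shields the other face, which sets the future carbinol carbon with oxygen trans to the ring B/C junction hydrogen.

Step 13
Reactants: 20 β,γ-epoxy lactone
Product: 21 CNP0529632.1 (target)
Conditions: DBU, toluene, 60 °C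
Reagents that add atoms: none
Why: E1cB opening of the β,γ-epoxy lactone: deprotonation α to the lactone carbonyl and anti elimination across the adjacent epoxide C–O bond give the conjugated alkene and the tertiary alcohol with retention at the carbinol carbon, and the α-stereocentre disappears.

**Compound list**
1 | cyclopentanone | O=C1CCCC1 | starting material
2 | meso-(1R,1'S)-[1,1'-bi(cyclopentane)]-2,2'-dione | O=C1CCC[C@H]1[C@H]1CCCC1=O | intermediate
3 | (2R)-2-[(1S,2R)-2-hydroxycyclopentyl]cyclopentan-1-one | O[C@@H]1CCC[C@H]1[C@H]1CCCC1=O | intermediate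
4 | trimethyl{[(1R,2S)-2-[(1R)-2-(trimethylsilyloxy)cyclopent-2-en-1-yl]cyclopentyl]oxy}silane | C[Si](C)(C)O[C@@H]1CCC[C@H]1[C@H]1CCC=C1O[Si](C)(C)C | intermediate
5 | (5R)-5-[(1S,2R)-2-(trimethylsilyloxy)cyclopentyl]cyclopent-2-en-1-one | C[Si](C)(C)O[C@@H]1CCC[C@H]1[C@H]1CC=CC1=O | intermediate
6 | (5R)-5-[(1S,2R)-2-hydroxycyclopentyl]cyclopent-2-en-1-one | O[C@@H]1CCC[C@H]1[C@H]1CC=CC1=O | intermediate
7 | (5R)-5-[(1S)-2-oxocyclopentyl]cyclopent-2-en-1-one | O=C1CCC[C@H]1[C@H]1CC=CC1=O | intermediate
8 | (5R)-5-[(1S,2E)-2-(hydroxyimino)cyclopentyl]cyclopent-2-en-1-one | O/N=C1\CCC[C@H]1[C@H]1CC=CC1=O | intermediate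
9 | (5R)-5-[(1S,2E)-2-(methanesulfonyloxyimino)cyclopentyl]cyclopent-2-en-1-one | CS(=O)(=O)O/N=C1\CCC[C@H]1[C@H]1CC=CC1=O | intermediate
10 | (5R)-5-[(2S)-6-methyl-2,3,4,5-tetrahydropyridin-2-yl]cyclopent-2-en-1-one | CC1=N[C@@H](CCC1)[C@H]1CC=CC1=O | intermediate
11 | (1R,5R)-1-methyl-5-[(2S)-6-methyl-2,3,4,5-tetrahydropyridin-2-yl]cyclopent-2-en-1-ol | CC1=N[C@@H](CCC1)[C@H]1CC=C[C@@]1(C)O | intermediate
12 | (1R,5R)-1-methyl-5-[(2S,6S)-6-methylpiperidin-2-yl]cyclopent-2-en-1-ol | N1[C@@H](C)CCC[C@H]1[C@H]1CC=C[C@@]1(C)O | intermediate
13 | 1-[(2S,6S)-2-[(1R,2R)-2-hydroxy-2-methylcyclopent-3-en-1-yl]-6-methylpiperidin-1-yl]ethan-1-one | CC(=O)N1[C@@H](C)CCC[C@H]1[C@H]1CC=C[C@@]1(C)O | intermediate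
14 | cyclohex-1-ene-1-carbaldehyde | O=CC1=CCCCC1 | starting material
15 | malonic acid | OC(=O)CC(=O)O | starting material
16 | (2E)-3-(cyclohex-1-en-1-yl)prop-2-enoic acid | OC(=O)/C=C/C1=CCCCC1 | intermediate
17 | (2E)-3-(cyclohex-1-en-1-yl)prop-2-enoyl chloride | ClC(=O)/C=C/C1=CCCCC1 | intermediate
18 | (1R,5R)-5-[(2S,6S)-1-acetyl-6-methylpiperidin-2-yl]-1-methylcyclopent-2-en-1-yl (2E)-3-(cyclohex-1-en-1-yl)prop-2-enoate | CC(=O)N1[C@@H](C)CCC[C@H]1[C@H]1CC=C[C@@]1(C)OC(=O)/C=C/C1=CCCCC1 | intermediate
19 | Diels–Alder adduct (trans-fused β,γ-unsaturated lactone) | CC(=O)N1[C@@H](C)CCC[C@H]1[C@H]1C[C@@H]2[C@H]3[C@H](C=C4CCCC[C@@H]24)C(=O)O[C@@]13C | intermediate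
20 | β,γ-epoxy lactone | CC(=O)N1[C@@H](C)CCC[C@H]1[C@H]1C[C@@H]2[C@H]3[C@H]([C@H]4O[C@]45CCCC[C@@H]25)C(=O)O[C@@]13C | intermediate
21 | CNP0529632.1 | CC(=O)N1[C@@H](C)CCC[C@H]1[C@H]1C[C@@H]2[C@H]3C(=C[C@]4(O)CCCC[C@@H]24)C(=O)O[C@@]13C | target

**Step count**
Total: 13 steps. Longest linear sequence: 12 steps (steps 1–8 and 10–13); step 9 is a one-step side branch.

**Steps most likely to fail, with fallbacks**

Step 7. Methyl transfer from aluminium to the enone carbonyl may be slow or poorly face-selective, and the transient keto-imine may enolize and condense with the neighbouring carbonyl before it is methylated. The fallback installs the carbinol methyl with an organocerium reagent before the ring expansion. It sets out from 6: MeLi/CeCl3 (THF, −78 °C) should add 1,2 to the enone anti to the ring substituent to give the diol (1R,5R)-5-[(1S,2R)-2-hydroxycyclopentyl]-1-methylcyclopent-2-en-1-ol F1. Dess–Martin periodinane should oxidize only the secondary alcohol to the hydroxy ketone (2S)-2-[(1R,2R)-2-hydroxy-2-methylcyclopent-3-en-1-yl]cyclopentan-1-one F2, which may rest partly as its lactol. NH2OH·HCl/NaOAc should give the E-oxime F3 and MeSO2Cl/Et3N the oxime mesylate F4. Me3Al followed by i-Bu2AlH then effects only the Beckmann rearrangement–methylation–reduction (through 11), and the route is rejoined at 12.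

Step 11. The unactivated cyclopentene may add too slowly to the dienoate, so that ionization or thermal elimination of the tertiary allylic ester and diene polymerization take over; the endo mode may also compete. The fallback uses an ether tether and restores the lactone oxidation level afterwards. It sets out from 13, with the partner made from 16: LiAlH4 should reduce 16 to the dienol (2E)-3-(cyclohex-1-en-1-yl)prop-2-en-1-ol F5, and PBr3 should convert it into the allylic bromide F6. KH and F6 should alkylate the alkoxide of 13 to the allyl ether F7. Its intramolecular Diels–Alder reaction (toluene, 170 °C) has neither the ester conformational penalty nor a thermolabile ester and should give the tetrahydrofuran adduct F8 through the same exo mode. mCPBA should give the epoxide F9, and RuCl3 (cat.)/NaIO4 should oxidize the only ether CH2 to the lactone carbonyl, which rejoins the route at 20.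

Step 2. The enzyme may not distinguish the two enantiotopic carbonyl groups well enough, or may reduce on to the diol. The fallback is a chemical desymmetrization by enantiotopic-group-selective enolization. It sets out from 2: the chiral lithium amide LiN[CH(CH3)Ph]2 (appropriate enantiomer) with Me3SiCl as internal quench (THF, −100 °C) should remove an α'-proton of one carbonyl group only and give the enol silane (2S)-2-[(1R)-2-(trimethylsilyloxy)cyclopent-2-en-1-yl]cyclopentan-1-one F10. Pd(OAc)2 in MeCN should convert it directly into the enone, so that the route is rejoined at 7 and steps 3 and 4 are not needed.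

Further compounds
F1 | step 7 | (1R,5R)-5-[(1S,2R)-2-hydroxycyclopentyl]-1-methylcyclopent-2-en-1-ol | O[C@@H]1CCC[C@H]1[C@H]1CC=C[C@@]1(C)O
F2 | step 7 | (2S)-2-[(1R,2R)-2-hydroxy-2-methylcyclopent-3-en-1-yl]cyclopentan-1-one | O=C1CCC[C@H]1[C@H]1CC=C[C@@]1(C)O
F3 | step 7 | (1R,5R)-5-[(1S,2E)-2-(hydroxyimino)cyclopentyl]-1-methylcyclopent-2-en-1-ol | O/N=C1\CCC[C@H]1[C@H]1CC=C[C@@]1(C)O
F4 | step 7 | (1R,5R)-5-[(1S,2E)-2-(methanesulfonyloxyimino)cyclopentyl]-1-methylcyclopent-2-en-1-ol | CS(=O)(=O)O/N=C1\CCC[C@H]1[C@H]1CC=C[C@@]1(C)O
F5 | step 11 | (2E)-3-(cyclohex-1-en-1-yl)prop-2-en-1-ol | OC/C=C/C1=CCCCC1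
F6 | step 11 | 1-[(1E)-3-bromoprop-1-en-1-yl]cyclohex-1-ene | BrC/C=C/C1=CCCCC1
F7 | step 11 | 1-[(2S,6S)-2-[(1R,2R)-2-{[(2E)-3-(cyclohex-1-en-1-yl)prop-2-en-1-yl]oxy}-2-methylcyclopent-3-en-1-yl]-6-methylpiperidin-1-yl]ethan-1-one | CC(=O)N1[C@@H](C)CCC[C@H]1[C@H]1CC=C[C@@]1(C)OC/C=C/C1=CCCCC1
F8 | step 11 | tetrahydrofuran analogue of 19 (CH2 in place of the lactone C=O) | CC(=O)N1[C@@H](C)CCC[C@H]1[C@H]1C[C@@H]2[C@H]3[C@H](C=C4CCCC[C@@H]24)CO[C@@]13C
F9 | step 11 | tetrahydrofuran analogue of 20 (CH2 in place of the lactone C=O) | CC(=O)N1[C@@H](C)CCC[C@H]1[C@H]1C[C@@H]2[C@H]3[C@H]([C@H]4O[C@]45CCCC[C@@H]25)CO[C@@]13C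
F10 | step 2 | (2S)-2-[(1R)-2-(trimethylsilyloxy)cyclopent-2-en-1-yl]cyclopentan-1-one | O=C1CCC[C@H]1[C@H]1CCC=C1O[Si](C)(C)C
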